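The cyclobutane of cardopatine is C2-symmetric: the axis bisects the C1–C2 bond (the two CH carbons that carry the alkynyl arms) and the C3–C4 bond (the two CH2 carbons), so ring atoms C1/C4 and C2/C3 are the vinyl groups of two identical halves. Everything rests on the biomimetic head-to-head dimerisation of the achiral enyne 5-(but-3-en-1-ynyl)-2,2'-bithiophene. One enantioselective radical-cation [2+2] cycloaddition should form the C3–C4 and C1–C2 bonds, close the four-membered ring and set both stereocentres as (1R,2R). The precursor is the acyclic monomer, available in two steps from 2,2'-bithiophene-5-carbaldehyde.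

Key step: step 3

Assumption: the sense of induction of the chiral anion on this substrate class cannot be predicted. Both antipodes of the anion are accessible from (R)- or (S)-BINOL, and the one that leads to (1R,2R)-6 is fixed in a first run analysed on a chiral stationary phase. Enyne 5 is handled in amber glassware and used soon after it is made.

Step 1
Reactants: 1 2,2'-bithiophene-5-carbaldehyde
Product: 3 5-ethynyl-2,2'-bithiophene, via diazoalkene 2 (not isolated)
Conditions: Ohira–Bestmann reagent (1.3 equiv), K2CO3 (2 equiv), MeOH, 0 °C to rt
Reagents that add atoms: dimethyl (1-diazo-2-oxopropyl)phosphonate (Ohira–Bestmann reagent), CC(=O)C(=[N+]=[N-])P(=O)(OC)OC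
Why: Seyferth–Gilbert homologation in the Ohira–Bestmann variant, in which methanolysis of the reagent gives the dimethyl (diazomethyl)phosphonate anion, Horner–Wadsworth–Emmons olefination of the non-enolisable aldehyde gives diazoalkene 2, and loss of N2 with a 1,2-hydrogen shift gives the terminal alkyne; no stereocentre is formed.

Step 2
Reactants: 3 5-ethynyl-2,2'-bithiophene; 4 vinyl bromide (1 M in THF, 3 equiv)
Product: 5 5-(but-3-en-1-yn-1-yl)-2,2'-bithiophene
Conditions: Pd(PPh3)4 (3 mol%), CuI (copper iodide, 6 mol%), iPr2NH, THF, 0 °C to rt, sealed vessel, dark
Reagents that add atoms: none
Why: Sonogashira coupling, in which vinyl bromide adds oxidatively to zerovalent palladium, the copper acetylide of 3 transmetalates and reductive elimination gives the conjugated enyne, with the thiophene C–H bonds untouched; no stereocentre is formed.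

Step 3
Reactants: 5 5-(but-3-en-1-yn-1-yl)-2,2'-bithiophene (two molecules)
Product: 6 cardopatine, (1R,2R)-1,2-bis[(2,2'-bithiophen-5-yl)ethynyl]cyclobutane
Conditions: 9-mesitylthioxanthylium salt of an enantiopure BINOL-derived N-triflyl imidodiphosphorimidate anion (3 mol%, whichever enantiomer leads to (1R,2R)-6), green LEDs (525 nm), CH2Cl2 (0.2 M), −78 °C, argon
Reagents that add atoms: none
Why: Proposed new method: green light excites the thioxanthylium cation, which takes one electron from 5; the radical cation of 5, held as a contact ion pair by the confined chiral anion, bonds through its vinyl CH2 terminus to the CH2 terminus of a second, neutral molecule of 5 (C3–C4), and the resulting 1,4-distonic radical cation (a propargyl radical and a bithienyl-stabilised propargyl cation) collapses at the two propargylic carbons (C1–C2) to the cyclobutane radical cation, which is reduced to 6 by a further molecule of 5 in a chain or by the reduced photocatalyst. The closest known reaction type is the radical-cation [2+2] cyclodimerisation of terminal vinyl donors such as N-vinylcarbazole and 4-methoxystyrene to head-to-head trans-1,2-disubstituted cyclobutanes, together with its enantioselective form under a photoredox cation paired with a confined imidodiphosphorimidate anion, which is shown on styrenes but not on 1,3-enynes or for propargylic stereocentres. The four-membered ring closes as a stepwise formal [2+2] cycloaddition, with the intermolecular tail-to-tail bond first and ring closure by radical–cation combination second. Both stereocentres, C1 and C2, arise in that closure: the trans relation should follow from the two rod-like arms and the bulky anion avoiding each other, and the absolute (1R,2R) sense from the chiral anion shielding one face of the propargylic cation (catalyst control). The step needs head-to-head regioselectivity, secured because only bonding through the unsubstituted CH2 termini leaves spin and charge in conjugated propargylic positions, and chemoselectivity for the vinyl group over oxidative coupling at the free 5'-position of the bithiophene, which the low stationary concentration of radical cation, the low temperature and the large excess of neutral olefin should favour. Re-oxidation of 6 should be disfavoured because its 5-alkynylbithiophene chromophore is less extended, hence harder to oxidise, than the enyne of 5.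

Compound list
1 | 2,2'-bithiophene-5-carbaldehyde | O=Cc1ccc(-c2cccs2)s1 | starting material
2 | 5-(2-diazoethenyl)-2,2'-bithiophene (diazoalkene, not isolated) | [N-]=[N+]=C=Cc1ccc(-c2cccs2)s1 | intermediate
3 | 5-ethynyl-2,2'-bithiophene | C#Cc1ccc(-c2cccs2)s1 | intermediate
4 | vinyl bromide (bromoethene) | C=CBr | starting material
5 | 5-(but-3-en-1-yn-1-yl)-2,2'-bithiophene | C=CC#Cc1ccc(-c2cccs2)s1 | intermediate
6 | cardopatine, (1R,2R)-1,2-bis[(2,2'-bithiophen-5-yl)ethynyl]cyclobutane | C(#C[C@@H]1CC[C@H]1C#Cc1ccc(-c2cccs2)s1)c1ccc(-c2cccs2)s1 | target

Total step count: 3. Longest linear sequence: 3 steps (1 to 3 to 5 to 6).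

Steps most likely to fail

Step 3 (Proposed new method). Oxidative carbon–carbon coupling through the unsubstituted 5'-positions of the bithiophene may outrun the cycloaddition and lead to oligomerisation. The anion may also discriminate poorly between the faces of a propargylic carbon that lies far from the centre of charge, and reversible ring opening at the radical-cation stage may erode both the trans preference and the enantiomeric purity. The fallback sets out from 5 and avoids radical cations altogether. Triplet energy transfer from thioxanthen-9-one (10 mol%, 405 nm LEDs, degassed CH2Cl2, rt) should give the head-to-head [2+2] photodimers through a 1,4-biradical that closes at its two propargylic carbons. The trans dimer forms as the racemate, that is 6 together with its (1S,2S)-enantiomer F1, beside the meso cis isomer isocardopatine F2. F2 is removed on silica gel, and 6 is separated from F1 by preparative HPLC on an amylose tris(3,5-dimethylphenylcarbamate) stationary phase. The fallback comes back to the route at 6.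

Step 2. Oxidative homocoupling of the terminal alkyne (Glaser pathway), escape of the volatile vinyl bromide and light- or radical-induced oligomerisation of the enyne during isolation may lower the throughput. The fallback sets out from 3 and builds the vinyl group by elimination instead of cross-coupling. Deprotonation with n-BuLi (THF, −78 °C) and addition of the lithium acetylide to acetaldehyde should give racemic 4-(2,2'-bithiophen-5-yl)but-3-yn-2-ol F3. Mesylation (MsCl, Et3N, CH2Cl2, 0 °C) gives 4-(2,2'-bithiophen-5-yl)but-3-yn-2-yl methanesulfonate F4, which is not stored. Elimination with DBU (toluene, rt to 60 °C) can only take a methyl hydrogen and so gives the terminal enyne. The fallback comes back at 5.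

Step 1. The Horner–Wadsworth–Emmons addition to the electron-rich, weakly electrophilic thienyl aldehyde may be slow, so that the diazophosphonate decays before conversion is complete, and the alkylidene carbene may be trapped by methanol. The fallback sets out from 1 and uses the Corey–Fuchs sequence. CBr4 and PPh3 (CH2Cl2, 0 °C) should give 5-(2,2-dibromoethenyl)-2,2'-bithiophene F5. n-BuLi (2.2 equiv, THF, −78 °C, then aqueous NH4Cl) gives the alkyne by bromine–lithium exchange and Fritsch–Buttenberg–Wiechell rearrangement; any lithiation of the thiophene terminus is reversed on protonation. The fallback comes back at 3.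

Further compounds
F1 | step 3 | (1S,2S)-1,2-bis[(2,2'-bithiophen-5-yl)ethynyl]cyclobutane (enantiomer of 6) | C(#C[C@H]1CC[C@@H]1C#Cc1ccc(-c2cccs2)s1)c1ccc(-c2cccs2)s1
F2 | step 3 | (1R,2S)-1,2-bis[(2,2'-bithiophen-5-yl)ethynyl]cyclobutane (meso cis isomer, isocardopatine) | C(#C[C@@H]1CC[C@@H]1C#Cc1ccc(-c2cccs2)s1)c1ccc(-c2cccs2)s1
F3 | step 2 | 4-(2,2'-bithiophen-5-yl)but-3-yn-2-ol (racemic) | CC(O)C#Cc1ccc(-c2cccs2)s1
F4 | step 2 | 4-(2,2'-bithiophen-5-yl)but-3-yn-2-yl methanesulfonate (racemic) | CC(OS(C)(=O)=O)C#Cc1ccc(-c2cccs2)s1
F5 | step 1 | 5-(2,2-dibromoethenyl)-2,2'-bithiophene | BrC(Br)=Cc1ccc(-c2cccs2)s1
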